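**Plan**

Atom labels: ring C1 (C=O), C2=C3, C4 (OMe), C5 (CH2), C6 (quaternary); side chain C8 (CHMe) and C7 (CH(OAc)aryl).
Retrosynthesis: the C7 acetate goes back to a silyl ether and the allyl group to a formyl group on C6. The cyclohexenone is then cut at C1–C6 and C4–C5, which is possible because the C1 carbonyl oxygen and the C4 ether oxygen stand 1,4 across the C2=C3 double bond of a ring whose C6 is quaternary – the imprint of an opened 2-alkoxyfuran cycloadduct. The remaining enal is cut at its methylidene carbon and at C7–C8.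
Forward: the open chain C7–C8 is made first from 3,4,5-trimethoxybenzaldehyde and extended to a 2-substituted acrolein. The only ring formed, the cyclohexenone, arises in one operation from 2-methoxyfuran. O-Methylation at C4, conversion of CHO into allyl and exchange of silyl for acetyl follow.
Stereochemistry: C7 and C8 come from a catalyst-controlled syn-crotylboration, C6 from addition of the furan to the Re face of the enal under the influence of C8, and C4 from the endo position of the aluminium-bound formyl group in the cycloaddition.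

Key step: step 6

Assumption: the (R)-configured phosphoric acid of step 1 is taken to direct the boronate to the Re face of the aryl aldehyde, as it does in the parent allylboration; should the sense be opposite, the (S)-acid is used.

**Route**

Step 1
Reactants: 1 3,4,5-trimethoxybenzaldehyde; 2 (Z)-crotylboronic acid pinacol ester
Product: 4 (1R,2S)-2-methyl-1-(3,4,5-trimethoxyphenyl)but-3-en-1-ol, via pinacol borate ester 3 (not isolated)
Conditions: (R)-3,3'-bis(2,4,6-triisopropylphenyl)-1,1'-binaphthyl-2,2'-diyl hydrogen phosphate (5 mol %), 4 Å MS, toluene, −30 °C; then aqueous work-up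
Reagents that add atoms: none
Why: Chiral phosphoric acid-catalysed crotylboration through a closed chair transition state, in which the (Z)-geometry of the boronate translates into the syn relationship of C7–O and C8–Me and the acid, bound to the boronate oxygen and the formyl hydrogen, directs addition to the Re face of the aldehyde, so that C7 becomes R and C8 becomes S.

Step 2
Reactants: 4 (1R,2S)-2-methyl-1-(3,4,5-trimethoxyphenyl)but-3-en-1-ol
Product: 5 tert-butyl(dimethyl){[(1R,2S)-2-methyl-1-(3,4,5-trimethoxyphenyl)but-3-en-1-yl]oxy}silane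
Conditions: TBSOTf, 2,6-lutidine, CH2Cl2, 0 °C
Reagents that add atoms: tert-butyldimethylsilyl trifluoromethanesulfonate, CC(C)(C)[Si](C)(C)OS(=O)(=O)C(F)(F)F
Why: Silylation of a secondary benzylic alcohol by a silyl triflate with a hindered pyridine base is routine, touches no stereocentre and installs an ether that neither ionises nor chelates under the aluminium Lewis acid of step 6.

Step 3
Reactants: 5 tert-butyl(dimethyl){[(1R,2S)-2-methyl-1-(3,4,5-trimethoxyphenyl)but-3-en-1-yl]oxy}silane
Product: 7 (3S,4R)-4-[(tert-butyldimethylsilyl)oxy]-3-methyl-4-(3,4,5-trimethoxyphenyl)butan-1-ol, via B-alkyl-9-borabicyclononane 6 (not isolated)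
Conditions: 9-borabicyclo[3.3.1]nonane (9-BBN), THF, 0 °C to rt; then NaOH, H2O2, 0 °C
Reagents that add atoms: hydrogen peroxide, OO
Why: Hydroboration–oxidation, in which the bulky dialkylborane places boron on the terminal carbon of the monosubstituted alkene (anti-Markovnikov) and alkaline peroxide replaces boron by hydroxyl, with no stereocentre formed or disturbed.

Step 4
Reactants: 7 (3S,4R)-4-[(tert-butyldimethylsilyl)oxy]-3-methyl-4-(3,4,5-trimethoxyphenyl)butan-1-ol
Product: 8 (3S,4R)-4-[(tert-butyldimethylsilyl)oxy]-3-methyl-4-(3,4,5-trimethoxyphenyl)butanal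
Conditions: Dess–Martin periodinane, CH2Cl2, 0 °C to rt
Reagents that add atoms: none
Why: Dess–Martin oxidation takes the primary alcohol to the aldehyde without over-oxidation under near-neutral conditions that leave the silyl ether and the stereocentre at the β-carbon intact.

Step 5
Reactants: 8 (3S,4R)-4-[(tert-butyldimethylsilyl)oxy]-3-methyl-4-(3,4,5-trimethoxyphenyl)butanal
Product: 10 (3S,4R)-4-[(tert-butyldimethylsilyl)oxy]-3-methyl-2-methylidene-4-(3,4,5-trimethoxyphenyl)butanal, via Mannich base 9 (not isolated)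
Conditions: CH2=NMe2+ I− (Eschenmoser's salt), Et3N, CH2Cl2, rt
Reagents that add atoms: N,N-dimethylmethyleneiminium iodide, C=[N+](C)C.[I-]
Why: α-Methylenation by a Mannich reaction of the enolisable aldehyde with the preformed iminium salt followed by base-induced elimination of dimethylamine from 9, in which the C8 stereocentre at the β-carbon takes no part in the enol and is kept.

Step 6
Reactants: 10 (3S,4R)-4-[(tert-butyldimethylsilyl)oxy]-3-methyl-2-methylidene-4-(3,4,5-trimethoxyphenyl)butanal; 11 2-methoxyfuran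
Product: 13 (1R,5R)-1-[(1R,2S)-1-[(tert-butyldimethylsilyl)oxy]-1-(3,4,5-trimethoxyphenyl)propan-2-yl]-5-hydroxy-2-oxocyclohex-3-ene-1-carbaldehyde, via bridged ketal 12 (not isolated)
Conditions: 11 (3 equiv), Me2AlCl (1.2 equiv), CH2Cl2, −78 °C; then aq. NaH2PO4, THF, 0 °C
Reagents that add atoms: water, O
Why: Me2AlCl binds the formyl oxygen of 10, the furan carbon remote from the methoxy group attacks the methylene carbon (C5) and the methoxy-bearing carbon bonds to the α-carbon (C6) in a concerted but strongly asynchronous [4+2] addition, whose stepwise limit (Michael addition, then closure of the aluminium enolate on the oxocarbenium ion) leads to the same 1-methoxy-7-oxanorbornene 12. Mildly acidic water then cleaves the oxygen bridge at the ketal carbon, leaving the ketone at C1 conjugated with C2=C3 and the furan oxygen as the C4 hydroxyl, and no aromatisation can follow because C6 is quaternary. The closest known reaction type is the Lewis acid-promoted Diels–Alder addition of 2-alkoxyfurans to acrylic dienophiles with hydrolytic opening of the bridged ketals to 4-hydroxycyclohex-2-enones. The six-membered carbocycle closes in the cycloaddition mode, C1–C6 and C4–C5 being formed suprafacially on both partners (a 6-exo-trig attack of the enolate on C1 in the stepwise limit). C6 is set by C8, since with C8–H near the enal plane on the methylene side the methyl group and the bulky CH(OTBS)aryl group occupy opposite faces and the furan adds to the methyl-bearing Re face, while C4 is set relative to C6 by the endo position of the aluminium-bound formyl group, which leaves the branched side chain in the open exo sector beside the oxygen bridge and hence cis to the C4 oxygen. The step needs regio-, face-, endo- and periselectivity: the donor methoxy group polarises the furan for the required orientation, C8 and the endo preference of the complexed carbonyl give the next two, and the proton-scavenging Al–Me bonds together with the low temperature hold back rearomatisation of the Michael intermediate to a 5-alkylated furan.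

Step 7
Reactants: 13 (1R,5R)-1-[(1R,2S)-1-[(tert-butyldimethylsilyl)oxy]-1-(3,4,5-trimethoxyphenyl)propan-2-yl]-5-hydroxy-2-oxocyclohex-3-ene-1-carbaldehyde
Product: 14 (1R,5R)-1-[(1R,2S)-1-[(tert-butyldimethylsilyl)oxy]-1-(3,4,5-trimethoxyphenyl)propan-2-yl]-5-methoxy-2-oxocyclohex-3-ene-1-carbaldehyde
Conditions: Me3OBF4, 1,8-bis(dimethylamino)naphthalene, CH2Cl2, 0 °C to rt
Reagents that add atoms: trimethyloxonium tetrafluoroborate, C[O+](C)C.F[B-](F)(F)F
Why: O-Methylation by Meerwein's salt with a non-nucleophilic proton scavenger alkylates the neutral hydroxyl, so that no alkoxide or nucleophilic base is present to deformylate the non-enolisable β-keto aldehyde and the C4–O bond is never broken (retention at C4).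

Step 8
Reactants: 14 (1R,5R)-1-[(1R,2S)-1-[(tert-butyldimethylsilyl)oxy]-1-(3,4,5-trimethoxyphenyl)propan-2-yl]-5-methoxy-2-oxocyclohex-3-ene-1-carbaldehyde
Product: 15 (4R,6S)-6-[(1R,2S)-1-[(tert-butyldimethylsilyl)oxy]-1-(3,4,5-trimethoxyphenyl)propan-2-yl]-4-methoxy-6-(2-methoxyethenyl)cyclohex-2-en-1-one (E/Z mixture)
Conditions: Ph3P(CH2OMe)Cl, KN(SiMe3)2, THF, −78 to 0 °C
Reagents that add atoms: (methoxymethyl)triphenylphosphonium chloride, COC[P+](c1ccccc1)(c1ccccc1)c1ccccc1.[Cl-]
Why: Wittig reaction of the non-stabilised α-alkoxy ylide, a reagent that homologates hindered aldehydes, should take the formyl group in preference to the more hindered and conjugated C1 ketone, the E/Z mixture being of no consequence and C6 being unable to epimerise.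

Step 9
Reactants: 15 (4R,6S)-6-[(1R,2S)-1-[(tert-butyldimethylsilyl)oxy]-1-(3,4,5-trimethoxyphenyl)propan-2-yl]-4-methoxy-6-(2-methoxyethenyl)cyclohex-2-en-1-one
Product: 16 2-[(1S,5R)-1-[(1R,2S)-1-[(tert-butyldimethylsilyl)oxy]-1-(3,4,5-trimethoxyphenyl)propan-2-yl]-5-methoxy-2-oxocyclohex-3-en-1-yl]acetaldehyde
Conditions: 1 M aq. HCl, THF, 0 °C to rt
Reagents that add atoms: water, O
Why: Acid hydrolysis of the enol ether (C-protonation to the oxocarbenium ion, addition of water, loss of methanol) is far faster than cleavage of the hindered secondary silyl ether or of the C4 methyl ether, and the resulting γ-keto aldehyde cannot condense to a furan because C6 carries no hydrogen.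

Step 10
Reactants: 16 2-[(1S,5R)-1-[(1R,2S)-1-[(tert-butyldimethylsilyl)oxy]-1-(3,4,5-trimethoxyphenyl)propan-2-yl]-5-methoxy-2-oxocyclohex-3-en-1-yl]acetaldehyde
Product: 17 (4R,6R)-6-[(1R,2S)-1-[(tert-butyldimethylsilyl)oxy]-1-(3,4,5-trimethoxyphenyl)propan-2-yl]-4-methoxy-6-(prop-2-en-1-yl)cyclohex-2-en-1-one
Conditions: Ph3PCH3Br, KN(SiMe3)2, THF, −78 to 0 °C
Reagents that add atoms: methyltriphenylphosphonium bromide, C[P+](c1ccccc1)(c1ccccc1)c1ccccc1.[Br-]
Why: Wittig methylenation is selective at low temperature for the unhindered aldehyde over the neopentyl enone carbonyl and completes the allyl group without touching a stereocentre.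

Step 11
Reactants: 17 (4R,6R)-6-[(1R,2S)-1-[(tert-butyldimethylsilyl)oxy]-1-(3,4,5-trimethoxyphenyl)propan-2-yl]-4-methoxy-6-(prop-2-en-1-yl)cyclohex-2-en-1-one
Product: 18 megaphone, (4R,6R)-6-[(1R,2S)-1-hydroxy-1-(3,4,5-trimethoxyphenyl)propan-2-yl]-4-methoxy-6-(prop-2-en-1-yl)cyclohex-2-en-1-one
Conditions: HF·pyridine, pyridine, THF, 0 °C to rt
Reagents that add atoms: none
Why: Cleavage of the Si–O bond by buffered HF·pyridine releases the C7 alcohol without breaking the C7–O bond and avoids basic conditions that could epimerise C4 through γ-deprotonation of the enone.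

Step 12
Reactants: 18 megaphone
Product: 19 megaphone acetate, (1R,2S)-2-[(1R,5R)-5-methoxy-2-oxo-1-(prop-2-en-1-yl)cyclohex-3-en-1-yl]-1-(3,4,5-trimethoxyphenyl)propyl acetate
Conditions: Ac2O, pyridine, 4-(dimethylamino)pyridine (cat.), CH2Cl2, rt
Reagents that add atoms: acetic anhydride, CC(=O)OC(C)=O
Why: Acylation of the secondary benzylic alcohol with acetic anhydride under nucleophilic catalysis proceeds with retention at C7 and should give the target.

**Compound list**

1 | 3,4,5-trimethoxybenzaldehyde | COc1cc(C=O)cc(OC)c1OC | starting material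
2 | (Z)-crotylboronic acid pinacol ester | C/C=C\CB1OC(C)(C)C(C)(C)O1 | starting material
3 | 4,4,5,5-tetramethyl-2-{[(1R,2S)-2-methyl-1-(3,4,5-trimethoxyphenyl)but-3-en-1-yl]oxy}-1,3,2-dioxaborolane | C=C[C@H](C)[C@@H](OB1OC(C)(C)C(C)(C)O1)c2cc(OC)c(OC)c(OC)c2 | intermediate (not isolated)
4 | (1R,2S)-2-methyl-1-(3,4,5-trimethoxyphenyl)but-3-en-1-ol | C=C[C@H](C)[C@@H](O)c1cc(OC)c(OC)c(OC)c1 | intermediate
5 | tert-butyl(dimethyl){[(1R,2S)-2-methyl-1-(3,4,5-trimethoxyphenyl)but-3-en-1-yl]oxy}silane | C=C[C@H](C)[C@@H](O[Si](C)(C)C(C)(C)C)c1cc(OC)c(OC)c(OC)c1 | intermediate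
6 | 9-[(3S,4R)-4-[(tert-butyldimethylsilyl)oxy]-3-methyl-4-(3,4,5-trimethoxyphenyl)butyl]-9-borabicyclo[3.3.1]nonane | C1CC2CCCC(C1)B2CC[C@H](C)[C@@H](O[Si](C)(C)C(C)(C)C)c3cc(OC)c(OC)c(OC)c3 | intermediate (not isolated)
7 | (3S,4R)-4-[(tert-butyldimethylsilyl)oxy]-3-methyl-4-(3,4,5-trimethoxyphenyl)butan-1-ol | OCC[C@H](C)[C@@H](O[Si](C)(C)C(C)(C)C)c1cc(OC)c(OC)c(OC)c1 | intermediate
8 | (3S,4R)-4-[(tert-butyldimethylsilyl)oxy]-3-methyl-4-(3,4,5-trimethoxyphenyl)butanal | O=CC[C@H](C)[C@@H](O[Si](C)(C)C(C)(C)C)c1cc(OC)c(OC)c(OC)c1 | intermediate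
9 | (3S,4R)-4-[(tert-butyldimethylsilyl)oxy]-2-[(dimethylamino)methyl]-3-methyl-4-(3,4,5-trimethoxyphenyl)butanal (both C2 epimers) | CN(C)CC(C=O)[C@H](C)[C@@H](O[Si](C)(C)C(C)(C)C)c1cc(OC)c(OC)c(OC)c1 | intermediate (not isolated)
10 | (3S,4R)-4-[(tert-butyldimethylsilyl)oxy]-3-methyl-2-methylidene-4-(3,4,5-trimethoxyphenyl)butanal | C=C(C=O)[C@H](C)[C@@H](O[Si](C)(C)C(C)(C)C)c1cc(OC)c(OC)c(OC)c1 | intermediate (key-step precursor)
11 | 2-methoxyfuran | COc1ccco1 | starting material
12 | (1R,2R,4R)-2-[(1R,2S)-1-[(tert-butyldimethylsilyl)oxy]-1-(3,4,5-trimethoxyphenyl)propan-2-yl]-1-methoxy-7-oxabicyclo[2.2.1]hept-5-ene-2-carbaldehyde | O=C[C@]1([C@H](C)[C@@H](O[Si](C)(C)C(C)(C)C)c2cc(OC)c(OC)c(OC)c2)C[C@@H]3C=C[C@@]1(OC)O3 | intermediate (not isolated)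
13 | (1R,5R)-1-[(1R,2S)-1-[(tert-butyldimethylsilyl)oxy]-1-(3,4,5-trimethoxyphenyl)propan-2-yl]-5-hydroxy-2-oxocyclohex-3-ene-1-carbaldehyde | O=C[C@]1([C@H](C)[C@@H](O[Si](C)(C)C(C)(C)C)c2cc(OC)c(OC)c(OC)c2)C[C@@H](O)C=CC1=O | intermediate (key-step product)
14 | (1R,5R)-1-[(1R,2S)-1-[(tert-butyldimethylsilyl)oxy]-1-(3,4,5-trimethoxyphenyl)propan-2-yl]-5-methoxy-2-oxocyclohex-3-ene-1-carbaldehyde | O=C[C@]1([C@H](C)[C@@H](O[Si](C)(C)C(C)(C)C)c2cc(OC)c(OC)c(OC)c2)C[C@@H](OC)C=CC1=O | intermediate
15 | (4R,6S)-6-[(1R,2S)-1-[(tert-butyldimethylsilyl)oxy]-1-(3,4,5-trimethoxyphenyl)propan-2-yl]-4-methoxy-6-(2-methoxyethenyl)cyclohex-2-en-1-one (E/Z mixture) | COC=C[C@]1([C@H](C)[C@@H](O[Si](C)(C)C(C)(C)C)c2cc(OC)c(OC)c(OC)c2)C[C@@H](OC)C=CC1=O | intermediate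
16 | 2-[(1S,5R)-1-[(1R,2S)-1-[(tert-butyldimethylsilyl)oxy]-1-(3,4,5-trimethoxyphenyl)propan-2-yl]-5-methoxy-2-oxocyclohex-3-en-1-yl]acetaldehyde | O=CC[C@]1([C@H](C)[C@@H](O[Si](C)(C)C(C)(C)C)c2cc(OC)c(OC)c(OC)c2)C[C@@H](OC)C=CC1=O | intermediate
17 | (4R,6R)-6-[(1R,2S)-1-[(tert-butyldimethylsilyl)oxy]-1-(3,4,5-trimethoxyphenyl)propan-2-yl]-4-methoxy-6-(prop-2-en-1-yl)cyclohex-2-en-1-one | C=CC[C@]1([C@H](C)[C@@H](O[Si](C)(C)C(C)(C)C)c2cc(OC)c(OC)c(OC)c2)C[C@@H](OC)C=CC1=O | intermediate
18 | megaphone, (4R,6R)-6-[(1R,2S)-1-hydroxy-1-(3,4,5-trimethoxyphenyl)propan-2-yl]-4-methoxy-6-(prop-2-en-1-yl)cyclohex-2-en-1-one | C=CC[C@]1([C@H](C)[C@@H](O)c2cc(OC)c(OC)c(OC)c2)C[C@@H](OC)C=CC1=O | intermediate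
19 | megaphone acetate, (1R,2S)-2-[(1R,5R)-5-methoxy-2-oxo-1-(prop-2-en-1-yl)cyclohex-3-en-1-yl]-1-(3,4,5-trimethoxyphenyl)propyl acetate | C=CC[C@]1([C@H](C)[C@@H](OC(C)=O)c2cc(OC)c(OC)c(OC)c2)C[C@@H](OC)C=CC1=O | target

**Count and risks**

Total step count: 12. Longest linear sequence: 12 steps (1 to 19); 2 and 11 enter as purchased reagents.

Steps most likely to fail:

Step 6. The furan may add to the Si face of C6, because the bias that C8 exerts through a 1,1-disubstituted alkene is modest. The formyl group may also take the exo position, or the Michael intermediate may lose a proton and rearomatise. The fallback sets out from 10 (with 11) and comes back at 13. The cycloaddition is run under reagent control with an enantiopure cationic oxazaborolidine, so that the catalyst and no longer C8 selects the face. The catalyst is the N-protonated triflimide salt of 3,3-diphenyl-1-(2-methylphenyl)tetrahydro-1H,3H-pyrrolo[1,2-c][1,3,2]oxazaborole, made from α,α-diphenylprolinol, tri-o-tolylboroxine and Tf2NH, and the antipode is chosen that opens the Re face of C6. Because 2-substituted acroleins commonly add under such catalysts with the formyl group exo, the bridged ketal then expected is the exo-formyl cycloadduct F1. It should open on the same aqueous work-up to the C4-epimeric hydroxy enone F2, which may rest partly as a bridged lactol but reacts through its open form. A Mitsunobu reaction (chloroacetic acid, PPh3, diisopropyl azodicarboxylate, THF, 0 °C) inverts C4 and should give the chloroacetate F3. Thiourea with NaHCO3 in ethanol then removes the chloroacetyl group under neutral conditions and returns 13.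

Step 8. The basic ylide or adventitious alkoxide may trigger retro-Claisen loss of the formyl group from the β-keto aldehyde, or attack at the neopentyl aldehyde may be slow enough for the enone to compete. The fallback sets out from 14 and comes back at 17, passing by 15 and 16. CH2=CHMgBr in THF at −78 °C, quenched cold, should add to the aldehyde alone and give the allylic alcohol F4 as a mixture of carbinol epimers that converge later. ClCO2Me and pyridine convert it into the methyl carbonate F5. Pd(OAc)2, n-Bu3P and HCO2NH4 in THF then generate zerovalent palladium, which ionises the carbonate to a π-allyl complex. Formate delivers hydride to the more substituted allyl terminus (regioselective formate reduction of allylic carbonates to 1-alkenes), which should give 17 directly.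

Step 7. O-Alkylation of the secondary allylic alcohol by the oxonium salt may stall, and long exposure may erode the β-keto aldehyde. The fallback sets out from 13 and comes back at 15 by inverting the order of operations. The Wittig reaction of step 8 is run on 13 with an extra equivalent of ylide, the C4 alkoxide being a spectator trans to the formyl group, and should give the hydroxy enol ether F6. With the aldehyde gone, methylation under neutral conditions (Ag2O, MeI, CH2Cl2, rt) then gives 15.

**Further compounds**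

F1 | step 6 | (1S,2R,4S)-2-[(1R,2S)-1-[(tert-butyldimethylsilyl)oxy]-1-(3,4,5-trimethoxyphenyl)propan-2-yl]-1-methoxy-7-oxabicyclo[2.2.1]hept-5-ene-2-carbaldehyde | O=C[C@]1([C@H](C)[C@@H](O[Si](C)(C)C(C)(C)C)c2cc(OC)c(OC)c(OC)c2)C[C@H]3C=C[C@]1(OC)O3
F2 | step 6 | (1R,5S)-1-[(1R,2S)-1-[(tert-butyldimethylsilyl)oxy]-1-(3,4,5-trimethoxyphenyl)propan-2-yl]-5-hydroxy-2-oxocyclohex-3-ene-1-carbaldehyde | O=C[C@]1([C@H](C)[C@@H](O[Si](C)(C)C(C)(C)C)c2cc(OC)c(OC)c(OC)c2)C[C@H](O)C=CC1=O
F3 | step 6 | (1R,5R)-5-[(1R,2S)-1-[(tert-butyldimethylsilyl)oxy]-1-(3,4,5-trimethoxyphenyl)propan-2-yl]-5-formyl-4-oxocyclohex-2-en-1-yl 2-chloroacetate | O=C[C@]1([C@H](C)[C@@H](O[Si](C)(C)C(C)(C)C)c2cc(OC)c(OC)c(OC)c2)C[C@@H](OC(=O)CCl)C=CC1=O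
F4 | step 8 | (4R,6R)-6-[(1R,2S)-1-[(tert-butyldimethylsilyl)oxy]-1-(3,4,5-trimethoxyphenyl)propan-2-yl]-6-(1-hydroxyprop-2-en-1-yl)-4-methoxycyclohex-2-en-1-one (both carbinol epimers) | C=CC(O)[C@]1([C@H](C)[C@@H](O[Si](C)(C)C(C)(C)C)c2cc(OC)c(OC)c(OC)c2)C[C@@H](OC)C=CC1=O
F5 | step 8 | 1-[(1R,5R)-1-[(1R,2S)-1-[(tert-butyldimethylsilyl)oxy]-1-(3,4,5-trimethoxyphenyl)propan-2-yl]-5-methoxy-2-oxocyclohex-3-en-1-yl]prop-2-en-1-yl methyl carbonate (both carbinol epimers) | C=CC(OC(=O)OC)[C@]1([C@H](C)[C@@H](O[Si](C)(C)C(C)(C)C)c2cc(OC)c(OC)c(OC)c2)C[C@@H](OC)C=CC1=O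
F6 | step 7 | (4R,6S)-6-[(1R,2S)-1-[(tert-butyldimethylsilyl)oxy]-1-(3,4,5-trimethoxyphenyl)propan-2-yl]-4-hydroxy-6-(2-methoxyethenyl)cyclohex-2-en-1-one (E/Z mixture) | COC=C[C@]1([C@H](C)[C@@H](O[Si](C)(C)C(C)(C)C)c2cc(OC)c(OC)c(OC)c2)C[C@@H](O)C=CC1=O
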